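X climbs to a shelf in both runs while Z stops at a floor, so I reckon with the Z left and not with the X made.

| setting | elm | alder | flask |
|---|---|---|---|
| Z | 0.017 M | 0.017 M | 0.017 M |
| D | 0.060 mM | 0.24 mM | 0.12 mM |
| remark | run made earlier | run made earlier |  |
| time |  |  | 5.0 min |

| run | time / min | X / % | Z / % |
|---|---|---|---|
| elm | 0.833 | 42.5 | 56.9 |
| elm | 1.50 | 71.7 | 28.3 |
| elm | 2.50 | 86.6 | 12.2 |
| elm | 3.00 | 89.8 | 10.2 |
| elm | 4.00 | 91.6 | 8.2 |
| elm | 5.00 | 93.0 | 8.0 |
| elm | 6.00 | 93.2 | 7.8 |
| alder | 0.333 | 35.7 | 63.1 |
| alder | 1.00 | 88.5 | 10.6 |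
| alder | 1.50 | 92.6 | 6.9 |
| alder | 2.50 | 93.5 | 7.5 |
| alder | 4.00 | 92.6 | 7.6 |
| alder | 5.00 | 93.8 | 6.3 |
| alder | 6.00 | 93.4 | 6.4 |

(each reading ± 0.5 percentage points)

- the average divides the monomer in chains by the number of chains begun, living and dead together
- the earlier runs do not show the number of chains; that part of a forecast is a guess

- average number of monomer units in a chain (chains begun, living or dead) at 5.0 min
- part of the Z that has reacted at 5.0 min

The last readings put that floor at 7.03% of the charge. Between 1.50 min and 2.50 min in elm, the excess of Z above the floor falls at 1.41 min⁻¹. I call this the clearing constant, the natural-log fall of the excess per minute, a pseudo-first-order constant.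

But the fall starts late. Run back, elm gives a lag of 0.457 min. If the constant grows in step with cD, alder's reading at 1.00 min gives 0.424 min, so I accept that scaling.

For the flask the constant is 2.83 min⁻¹, and by 5.0 min the excess has shrunk by a factor of 3.79 × 10⁵. So Z stands at the floor, and I expect c of 93.0%. If each D begins one chain, which the runs cannot show, dp is 132.

The forecast says 93.2% and 140, higher on dp than mine: “Incomplete initiator efficiency would raise dp”.

The flask gives 93.0% and 132.

    Z + J → G + X (k = 64.0 M⁻¹ s⁻¹)
    Z + G → X + G, rate k2*[G]*[Z] (k = 380 M⁻¹ s⁻¹)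
    X + G → Z + G, rate k3*[G] as long as [X] is above zero (k = 0.450 s⁻¹)
    D → J (k = 0.0380 s⁻¹)

One way for the forecast's c to fail is that excess Z still stands at the reading. A neighbour charged with cD of 3.0 × 10⁻⁵ M and read at the same 5.0 min tests this. Its clearing constant is 0.707 min⁻¹, and over 4.54 min that leaves an excess of 3.75%, so I reckon Z at 10.8%. The neighbour gives Z of 11.1% and c of 88.9%.

The runs come from a simulation on assumed constants; noise was put on by code.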